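**Numbering used throughout:** 1 2-methylbut-3-en-2-ol, 2 triethyl orthoacetate, 3 C7 ester, 4 β-keto ester, 5 mono-silyl enol ether, 6 bis-silyl diene, 7 but-3-yn-2-one, 8 cycloadduct (not isolated), 9 aryl methyl ketone, 10 enaminone (not isolated), 11 chromone, 12 arylboronic acid, 13 silylated flavanone, 14 target.

## The problem

IN0946 is a (2S)-flavanone: a chroman-4-one (ring A fused to the pyranone ring C) with a 3,4-dimethoxyphenyl group (ring B) at C2. Ring A is pentasubstituted: C4a carries the ketone carbon C4, C5 is the only CH, C6 and C8 carry 3-methylbut-2-enyl (prenyl) groups, C7 a free hydroxyl and C8a the ring oxygen O1. The single stereocentre C2 is benzylic, bound to O1 and β to the ketone. Base therefore opens ring C by retro-oxa-Michael elimination to the 2'-hydroxychalcone and recloses it without facial control; no second stereocentre can relay to C2, so it must be set by a reagent and must not meet base afterwards. The prenyl olefins lie ortho to phenolic oxygens, which add to them under strong acid (2,2-dimethylchromans), and they exclude hydrogenolysis, electrophilic halogen and most oxidants. Placing two prenyl groups on C6 and C8 of a preformed resorcinol ring is an O- versus C-alkylation and mono/bis/geminal selectivity problem, and O7 must be told apart from O1.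

The feature that the plan uses is the pattern of ring A itself. Read from C8a to C6, the atoms C8a(O)–C8(prenyl)–C7(O)–C6(prenyl) are an ester carbon, its α-carbon, a ketone carbon and its α'-carbon. This is a β-keto ester substituted on both flanking carbons, and because the two substituents are identical it is the head-to-tail Claisen dimer of one C7 ester. The remaining ring atoms, C5(H) and C4a with the C4 carbonyl on it, are the two sp carbons of a terminal ynone. Ring A can therefore be made by a [4+2] annulation instead of being decorated. A second feature is that C2 is the β-carbon of the vinylogous ester O1–C2=C3–C4=O of the corresponding chromone, so the stereocentre can be created last, from a flat precursor, by a catalyst and without base.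

## Retrosynthesis

**14 ⇒ 13.** The O7–Si bond is cut. The silyl ether is not added for this purpose: it is the enol silyl ether oxygen of the diene carried through, so the only cost is its removal. The forward reaction must free the phenol without generating an unbuffered phenoxide next to the base-labile C2.

**13 ⇒ 11 + 12.** The C2–C1' bond is cut, giving the achiral chromone 11 and the arylboronic acid 12. The neighbouring cut, O1–C2 (ring closure of a chalcone), creates C2 in a reversible step under the conditions that racemize it. The C2–aryl cut creates it in an irreversible carbometalation under neutral conditions, and it removes ring B and the stereocentre together. The forward reaction must be an enantioselective conjugate arylation that tolerates two trisubstituted olefins and a hindered aryl silyl ether.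

**11 ⇒ 9.** O1–C2 and C2–C3 are cut, and C2 is supplied as a formyl equivalent to the methyl ketone 9. The precursor is an ortho-hydroxyaryl methyl ketone whose other phenol is already silylated. The forward reaction needs only a condensation and a mildly acidic ring closure.

**9 ⇒ 6 + 7 (through 8).** This is the strategic cut: two bonds of ring A, C5–C6 and C4a–C8a, are broken. The ring falls into the four-carbon diene 6 (C8a, C8, C7, C6, with both prenyl chains and both oxygens in place) and the two-carbon ynone 7 (C4a, C5 and the acetyl group). The neighbouring plan keeps ring A from the aromatic pool and installs the prenyls by O-allylation, sigmatropic shift and olefin cross-metathesis on a resorcinol ketone. It is of comparable length, but each of its steps poses a selectivity question: alkylation of a chelated phenol, ortho against para migration, two-fold metathesis, later differentiation of the two phenols. In the construction, the positions of all five substituents follow from the connectivity of 6 and 7, and O7 and O8a emerge differentiated. The forward reaction must be a regioselective cycloaddition with aromatization.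

**6 ⇒ 5 ⇒ 4.** Two O–Si bonds are cut. The robust t-BuMe2Si group goes on the ketone oxygen (future O7) first and the labile Me3Si group on the ester oxygen (future O8a) second. The forward reactions are the standard two-stage enol silylation of a β-keto ester.

**4 ⇒ 3 + 3.** The C7–C8 bond is cut, which is the retro-Claisen condensation. Because C6 and C8 carry the same substituent, both halves are the same ester 3, and no crossed condensation or sequential alkylation of an acetoacetate is needed. The forward reaction must be a clean self-condensation.

**3 ⇒ 1 + 2.** The bond between the allylic CH2 and the CH2 next to the ester is cut (Johnson–Claisen retron). The trisubstituted olefin of each future prenyl group is created by the [3,3]-shift from the commodity tertiary alcohol 1 and the orthoester 2.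

## Roads not taken

**Alternative 1:** the obvious route. The cuts are O1–C2 and C2–C3 (aldol retron). Resacetophenone is prenylated to 1-[2,4-dihydroxy-3,5-bis(3-methylbut-2-en-1-yl)phenyl]ethanone A1, which is condensed with 3,4-dimethoxybenzaldehyde (Claisen–Schmidt) to the 2'-hydroxychalcone A2; the key step is its intramolecular oxa-Michael closure under a chiral base or acid. The chosen plan is better on three counts:
- The closure of A2 is reversible and runs under conditions that open the product, so C2 would be set under equilibration.
- Catalysts that give high selectivity in this ring closure rely on an extra activating group at the α-carbon, which costs steps and an acidic, hot decarboxylation that the prenyl-phenol pairs would not tolerate.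
- The free 4'-hydroxyl makes the enone of A2 a vinylogous acid and a poor acceptor, so protection is still needed, and A1 has to be obtained by decorating the arene.

**Alternative 2:** the biosynthetic order, flavanone first and prenyls last. Both C(aryl)–prenyl bonds are cut. (2S)-2-(3,4-Dimethoxyphenyl)-7-hydroxychroman-4-one A3 would be C-prenylated twice, either directly with a prenyl electrophile or through the 6,8-diiodide A4 and a two-fold cross-coupling with a prenyl-metal reagent under a zerovalent palladium catalyst. The positions are right, since C6 and C8 are the only activated carbons of ring A. The chosen plan is better for these reasons: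
- Direct alkylation needs the phenoxide, hence base on a formed flavanone, with ring opening and loss of configuration at C2.
- Direct alkylation also gives O-, mono-, bis- and geminal products, and acid-mediated variants close chromans.
- Iodination of A3 competes on the electron-rich ring B and at C3.
- Each coupling of an allyl-metal can deliver the linear or the branched (1,1-dimethylallyl) isomer, so two couplings give isomers of the same mass that are hard to separate.

In the chosen plan the prenyl groups are ordinary sp3 chains before any arene exists.

**Alternative 3:** ring A annulated onto a preformed, enantiopure ring C. The cuts are C4a–C5 and C8–C8a. (2S)-2-(3,4-Dimethoxyphenyl)-2,3-dihydro-4H-pyran-4-one A5 would come from a catalytic asymmetric hetero-Diels–Alder reaction of 3,4-dimethoxybenzaldehyde with 1-methoxy-3-(trimethylsilyloxy)buta-1,3-diene. Its C5=C6 bond would serve as the dienophile towards the 1-methoxy-3-silyloxy diene A6, and the key step is Diels–Alder reaction and aromatization. It would set C2 first by a dependable reaction, but the chosen plan is better for these reasons: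
- A5 is a vinylogous ester and an electron-rich, poor dienophile.
- In the adduct C8a carries a hydrogen and O1 lies β to the C7 carbonyl. The easy route to an arene is then E1cB expulsion of O1, which opens ring C and gives a para-hydroxyaryl ketone without the C8a–O bond.
- Avoiding that needs an extra leaving group at C4a and therefore more steps.

In the chosen plan C8a enters at the carboxyl oxidation level, so its oxygen cannot be lost.

Key step: step 5

## Route

Assumption: the catalyst of step 7 is taken to attack the chromone from the same face, relative to the enone, as it attacks carbocyclic enones, which makes the (R)-ligand the one leading to the (2S)-product; if the sense proves opposite, the (S)-ligand is used and nothing else changes.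

Step 1
Reactants: 1 2-methylbut-3-en-2-ol; 2 triethyl orthoacetate
Product: 3 ethyl 5-methylhex-4-enoate
Conditions: 2 (excess), EtCO2H (cat.), 140 °C, EtOH distilled off
Reagents that add atoms: none
Why: Johnson–Claisen rearrangement: acid-catalysed exchange gives the mixed ketene acetal of the tertiary allylic alcohol, and its [3,3]-shift transposes the allyl unit to give the γ,δ-unsaturated ester with the trisubstituted olefin of the future prenyl group.

Step 2
Reactants: 3 ethyl 5-methylhex-4-enoate (two molecules)
Product: 4 ethyl 7-methyl-2-(3-methylbut-2-en-1-yl)-3-oxooct-6-enoate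
Conditions: lithium diisopropylamide (0.55 equiv), THF, −78 to 25 °C; then 1 M HCl
Reagents that add atoms: none
Why: Claisen self-condensation: half of the ester is converted into its lithium enolate, which acylates the other half on warming, and deprotonation of the β-keto ester by the released ethoxide makes it irreversible; the head-to-tail union puts one chain on the α-carbon (future C8) and one on the γ-carbon (future C6).

Step 3
Reactants: 4 ethyl 7-methyl-2-(3-methylbut-2-en-1-yl)-3-oxooct-6-enoate
Product: 5 ethyl 3-[(tert-butyldimethylsilyl)oxy]-7-methyl-2-(3-methylbut-2-en-1-yl)octa-2,6-dienoate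
Conditions: t-BuMe2SiOSO2CF3, Et3N, CH2Cl2, 0 °C
Reagents that add atoms: tert-butyldimethylsilyl trifluoromethanesulfonate, CC(C)(C)[Si](C)(C)OS(=O)(=O)C(F)(F)F
Why: Soft enolization and O-silylation of the β-keto ester at its most acidic position give the conjugated 3-silyloxy-2-enoate; the geometry of the new double bond does not matter because it becomes the central single bond of the diene in step 4.

Step 4
Reactants: 5 ethyl 3-[(tert-butyldimethylsilyl)oxy]-7-methyl-2-(3-methylbut-2-en-1-yl)octa-2,6-dienoate
Product: 6 (3Z)-3-[(tert-butyldimethylsilyl)oxy]-1-ethoxy-7-methyl-2-(3-methylbut-2-en-1-yl)-1-[(trimethylsilyl)oxy]octa-1,3,6-triene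
Conditions: lithium diisopropylamide, THF, −78 °C; then Me3SiCl, −78 to 0 °C; pentane, filtration, used crude
Reagents that add atoms: chlorotrimethylsilane, C[Si](C)(C)Cl
Why: γ-Deprotonation of the 3-silyloxy-2-enoate gives the extended ester dienolate, which Me3SiCl traps on oxygen (the standard preparation of 1-alkoxy-1,3-bis(silyloxy)buta-1,3-dienes); the 3Z isomer, with the chain at C4 pointing outward, is expected and is the one that can adopt the s-cis conformation.

Step 5
Reactants: 6 (3Z)-3-[(tert-butyldimethylsilyl)oxy]-1-ethoxy-7-methyl-2-(3-methylbut-2-en-1-yl)-1-[(trimethylsilyl)oxy]octa-1,3,6-triene; 7 but-3-yn-2-one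
Product: 9 1-{4-[(tert-butyldimethylsilyl)oxy]-2-hydroxy-3,5-bis(3-methylbut-2-en-1-yl)phenyl}ethanone, via cyclohexadiene cycloadduct 8 (not isolated)
Conditions: toluene, −20 to 60 °C; then pyridinium p-toluenesulfonate (cat.), wet THF, 0 °C
Reagents that add atoms: none
Why: Diels–Alder reaction with aromatization, the known annulation of 1-alkoxy-1,3-bis(silyloxy)buta-1,3-dienes with acetylenic esters and ketones to 2,4-dioxygenated benzoates and aryl ketones. The three oxygen donors make the diene terminus C4 (future C6) the nucleophilic end, and the ynone is polarized towards its unsubstituted β-carbon (future C5); C6–C5 therefore forms ahead of C8a–C4a in an asynchronous [4+2] cycloaddition (at the stepwise limit a Mukaiyama–Michael addition followed by closure of the allenolate on the silyloxycarbenium carbon), and this polarity match secures the one regiochemistry needed, with the acetyl group next to the acetal carbon. Ring A is thus closed as a six-membered carbocycle by an intermolecular [4+2] ring formation from two open-chain components. Cycloadduct 8 is a cyclohexa-1,4-diene with a mixed O-ethyl O-silyl ketal at C8a and a hydrogen at C6; mild acid removes ethanol and the labile Me3Si group (1,4-elimination, or ketal hydrolysis to the dienone and tautomerization), and both paths leave a free hydroxyl on C8a, chelated to the acetyl group. The two sp3 centres of 8 are destroyed, so no stereocentre has to be controlled. No positional selectivity is asked of the arene, because both prenyl chains, O7 and O8a are already bonded to their carbons in 6, and the two oxygens emerge differentiated because O7 keeps the robust t-BuMe2Si group while O8a loses Me3Si. Chemoselectivity rests on the electron-poor alkyne being the only good dienophile present; the ketone carbonyl and the isolated trisubstituted olefins should not compete thermally.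

Step 6
Reactants: 9 1-{4-[(tert-butyldimethylsilyl)oxy]-2-hydroxy-3,5-bis(3-methylbut-2-en-1-yl)phenyl}ethanone
Product: 11 7-[(tert-butyldimethylsilyl)oxy]-6,8-bis(3-methylbut-2-en-1-yl)-4H-chromen-4-one, via enaminone 10 (not isolated)
Conditions: Me2NCH(OMe)2, toluene, 90 °C; evaporation; then AcOH, 60 °C
Reagents that add atoms: N,N-dimethylformamide dimethyl acetal, COC(OC)N(C)C
Why: Condensation of the methyl ketone with the amide acetal gives the enaminone, and weak acid then induces 6-endo addition of the chelated phenol and loss of dimethylamine (the standard enaminone route to 2,3-unsubstituted chromones); AcOH is too weak to add the phenol across the neighbouring prenyl olefin.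

Step 7
Reactants: 11 7-[(tert-butyldimethylsilyl)oxy]-6,8-bis(3-methylbut-2-en-1-yl)-4H-chromen-4-one; 12 (3,4-dimethoxyphenyl)boronic acid
Product: 13 (2S)-7-[(tert-butyldimethylsilyl)oxy]-2-(3,4-dimethoxyphenyl)-6,8-bis(3-methylbut-2-en-1-yl)-2,3-dihydro-4H-chromen-4-one
Conditions: Pd(OCOCF3)2 (10 mol %), (R)-t-BuPyOx (12 mol %), NH4PF6 (30 mol %), H2O (5 equiv), ClCH2CH2Cl, 60 °C
Reagents that add atoms: none
Why: Asymmetric conjugate addition of an arylboronic acid to a chromone under a cationic divalent palladium pyridine-oxazoline catalyst: transmetalation, enantiodetermining insertion of C2=C3 into the Pd–aryl bond and protonolysis of the palladium enolate by water. C2 is set by the ligand, whose tert-butyl group blocks one face of the bound enone, and no base is present, so the product cannot racemize by ring opening; the trisubstituted prenyl olefins should insert far more slowly than the enone.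

Step 8
Reactants: 13 (2S)-7-[(tert-butyldimethylsilyl)oxy]-2-(3,4-dimethoxyphenyl)-6,8-bis(3-methylbut-2-en-1-yl)-2,3-dihydro-4H-chromen-4-one
Product: 14 (2S)-2-(3,4-dimethoxyphenyl)-7-hydroxy-6,8-bis(3-methylbut-2-en-1-yl)-2,3-dihydro-4H-chromen-4-one
Conditions: Bu4NF, AcOH (1:1), THF, 0 °C
Reagents that add atoms: none
Why: Fluoride cleaves the aryl silyl ether, and AcOH buffers the phenoxide so that enolization at C3 and retro-oxa-Michael opening, the racemization path of C2, should not occur; the prenyl groups and the methyl ethers are inert.

## Compound list

1 | 2-methylbut-3-en-2-ol | CC(C)(O)C=C | starting material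
2 | triethyl orthoacetate (1,1,1-triethoxyethane) | CCOC(C)(OCC)OCC | starting material
3 | ethyl 5-methylhex-4-enoate | CCOC(=O)CCC=C(C)C | intermediate
4 | ethyl 7-methyl-2-(3-methylbut-2-en-1-yl)-3-oxooct-6-enoate (racemic at C2) | CCOC(=O)C(CC=C(C)C)C(=O)CCC=C(C)C | intermediate
5 | ethyl 3-[(tert-butyldimethylsilyl)oxy]-7-methyl-2-(3-methylbut-2-en-1-yl)octa-2,6-dienoate (either geometry at C2=C3) | CCOC(=O)C(CC=C(C)C)=C(O[Si](C)(C)C(C)(C)C)CCC=C(C)C | intermediate
6 | (3Z)-3-[(tert-butyldimethylsilyl)oxy]-1-ethoxy-7-methyl-2-(3-methylbut-2-en-1-yl)-1-[(trimethylsilyl)oxy]octa-1,3,6-triene | CCOC(O[Si](C)(C)C)=C(CC=C(C)C)/C(O[Si](C)(C)C(C)(C)C)=C/CC=C(C)C | intermediate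
7 | but-3-yn-2-one | CC(=O)C#C | starting material
8 | 1-{4-[(tert-butyldimethylsilyl)oxy]-6-ethoxy-3,5-bis(3-methylbut-2-en-1-yl)-6-[(trimethylsilyl)oxy]cyclohexa-1,4-dien-1-yl}ethanone (cycloadduct, not isolated, mixture of diastereomers) | CCOC1(O[Si](C)(C)C)C(CC=C(C)C)=C(O[Si](C)(C)C(C)(C)C)C(CC=C(C)C)C=C1C(C)=O | intermediate
9 | 1-{4-[(tert-butyldimethylsilyl)oxy]-2-hydroxy-3,5-bis(3-methylbut-2-en-1-yl)phenyl}ethanone | CC(=O)c1cc(CC=C(C)C)c(O[Si](C)(C)C(C)(C)C)c(CC=C(C)C)c1O | intermediate
10 | (2E)-1-{4-[(tert-butyldimethylsilyl)oxy]-2-hydroxy-3,5-bis(3-methylbut-2-en-1-yl)phenyl}-3-(dimethylamino)prop-2-en-1-one (enaminone, not isolated) | CN(C)/C=C/C(=O)c1cc(CC=C(C)C)c(O[Si](C)(C)C(C)(C)C)c(CC=C(C)C)c1O | intermediate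
11 | 7-[(tert-butyldimethylsilyl)oxy]-6,8-bis(3-methylbut-2-en-1-yl)-4H-chromen-4-one | O=c1ccoc2c(CC=C(C)C)c(O[Si](C)(C)C(C)(C)C)c(CC=C(C)C)cc12 | intermediate
12 | (3,4-dimethoxyphenyl)boronic acid | COc1ccc(B(O)O)cc1OC | starting material
13 | (2S)-7-[(tert-butyldimethylsilyl)oxy]-2-(3,4-dimethoxyphenyl)-6,8-bis(3-methylbut-2-en-1-yl)-2,3-dihydro-4H-chromen-4-one | COc1ccc([C@@H]2CC(=O)c3cc(CC=C(C)C)c(O[Si](C)(C)C(C)(C)C)c(CC=C(C)C)c3O2)cc1OC | intermediate
14 | (2S)-2-(3,4-dimethoxyphenyl)-7-hydroxy-6,8-bis(3-methylbut-2-en-1-yl)-2,3-dihydro-4H-chromen-4-one (IN0946) | COc1ccc([C@@H]2CC(=O)c3cc(CC=C(C)C)c(O)c(CC=C(C)C)c3O2)cc1OC | target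

## Step count and risks

Total: 8 steps. Longest linear sequence: 8 steps (1 to 14; compounds 2, 7 and 12 are purchased).

**Step 5 (key step).** The 2,4-disubstituted diene may populate the s-cis conformer poorly and react slowly. Bond formation may stop after the first C–C bond (Mukaiyama–Michael addition at the diene terminus without ring closure). The ketene acetal may be protodesilylated, or the ynone may oligomerize, before cycloaddition. During aromatization the enol silyl ether at C7 may be hydrolysed early, with loss of the differentiation of the two oxygens.

Fallback, setting out from 6 and returning at 9: the two ring bonds are made one after the other by ionic reactions with an sp3 electrophile instead of by cycloaddition with an alkyne. Diene 6 is alkylated at its terminus by 4,4-dimethoxybutan-2-one (Me3SiOSO2CF3 cat., CH2Cl2, −78 °C, vinylogous Mukaiyama reaction of the acetal). Aqueous acid work-up gives ethyl 5-methoxy-2,4-bis(3-methylbut-2-en-1-yl)-3,7-dioxooctanoate F1. NaOEt in EtOH at reflux then closes ring A by Dieckmann-type acylation of the methyl ketone α-carbon by the ester; β-elimination of methanol and enolization give 1-[2,4-dihydroxy-3,5-bis(3-methylbut-2-en-1-yl)phenyl]ethanone F2. Selective silylation of the non-chelated 4-hydroxyl (t-BuMe2SiCl, imidazole, DMF) gives 9.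

**Step 7.** Insertion may be slow because the 7-silyloxy group lowers the electrophilicity of C2. The electron-rich boronic acid may be lost by protodeboronation or homocoupling. The cationic palladium may engage the prenyl olefins (insertion or allylic activation). The silyl ether may be partly cleaved by the aqueous hexafluorophosphate medium. Facial selectivity on this 8-substituted chromone may be incomplete.

Fallback, setting out from 9 and returning at 14: Claisen–Schmidt condensation of 9 with 3,4-dimethoxybenzaldehyde (KOH, EtOH, 25 °C, the silyl ether being lost) gives (2E)-1-[2,4-dihydroxy-3,5-bis(3-methylbut-2-en-1-yl)phenyl]-3-(3,4-dimethoxyphenyl)prop-2-en-1-one F3. NaOAc in EtOH at reflux closes it to the racemic flavanone F4. Preparative chromatography on a chiral stationary phase gives 14; the (2R)-enantiomer F5 is returned to the racemate with base (ring opening and reclosure) and resubmitted.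

**Step 6.** The amide acetal may O-methylate the phenol. The aryl silyl ether, para to a carbonyl, may be cleaved by methanol and dimethylamine at 90 °C. Acid may add the C8a hydroxyl across the C8 prenyl olefin before the pyranone closes.

Fallback, setting out from 9 and returning at 11: C2 is introduced at the ester oxidation level by Claisen condensation of the methyl ketone with ethyl formate (NaH, THF, 0 to 25 °C). After work-up this gives the cyclic hemiacetal 7-[(tert-butyldimethylsilyl)oxy]-2-hydroxy-6,8-bis(3-methylbut-2-en-1-yl)-2,3-dihydro-4H-chromen-4-one F6, which is dehydrated (p-toluenesulfonic acid cat., toluene, 25 °C) to 11.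

**Step 8.** Cleavage may be slow because two prenyl groups flank the silyl ether. If the medium turns basic, C2 may racemize by enolization and retro-oxa-Michael ring opening.

Fallback, setting out from 11 and returning at 14: the protecting group is exchanged at the chromone stage, where no stereocentre is at risk, for one that is removed by acid, which does not open ring C. Bu4NF in THF converts 11 into 7-hydroxy-6,8-bis(3-methylbut-2-en-1-yl)-4H-chromen-4-one F7. MeOCH2Cl and i-Pr2NEt give 7-(methoxymethoxy)-6,8-bis(3-methylbut-2-en-1-yl)-4H-chromen-4-one F8. The conditions of step 7 with 12 give (2S)-2-(3,4-dimethoxyphenyl)-7-(methoxymethoxy)-6,8-bis(3-methylbut-2-en-1-yl)-2,3-dihydro-4H-chromen-4-one F9. HCl in MeOH at 25 °C gives 14.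

## Further compounds

F1 | step 5 | ethyl 5-methoxy-2,4-bis(3-methylbut-2-en-1-yl)-3,7-dioxooctanoate | CCOC(=O)C(CC=C(C)C)C(=O)C(CC=C(C)C)C(OC)CC(C)=O
F2 | step 5 | 1-[2,4-dihydroxy-3,5-bis(3-methylbut-2-en-1-yl)phenyl]ethanone | CC(=O)c1cc(CC=C(C)C)c(O)c(CC=C(C)C)c1O
F3 | step 7 | (2E)-1-[2,4-dihydroxy-3,5-bis(3-methylbut-2-en-1-yl)phenyl]-3-(3,4-dimethoxyphenyl)prop-2-en-1-one | COc1ccc(/C=C/C(=O)c2cc(CC=C(C)C)c(O)c(CC=C(C)C)c2O)cc1OC
F4 | step 7 | racemic 2-(3,4-dimethoxyphenyl)-7-hydroxy-6,8-bis(3-methylbut-2-en-1-yl)-2,3-dihydro-4H-chromen-4-one | COc1ccc(C2CC(=O)c3cc(CC=C(C)C)c(O)c(CC=C(C)C)c3O2)cc1OC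
F5 | step 7 | (2R)-2-(3,4-dimethoxyphenyl)-7-hydroxy-6,8-bis(3-methylbut-2-en-1-yl)-2,3-dihydro-4H-chromen-4-one | COc1ccc([C@H]2CC(=O)c3cc(CC=C(C)C)c(O)c(CC=C(C)C)c3O2)cc1OC
F6 | step 6 | 7-[(tert-butyldimethylsilyl)oxy]-2-hydroxy-6,8-bis(3-methylbut-2-en-1-yl)-2,3-dihydro-4H-chromen-4-one | O=C1CC(O)Oc2c(CC=C(C)C)c(O[Si](C)(C)C(C)(C)C)c(CC=C(C)C)cc12
F7 | step 8 | 7-hydroxy-6,8-bis(3-methylbut-2-en-1-yl)-4H-chromen-4-one | O=c1ccoc2c(CC=C(C)C)c(O)c(CC=C(C)C)cc12
F8 | step 8 | 7-(methoxymethoxy)-6,8-bis(3-methylbut-2-en-1-yl)-4H-chromen-4-one | O=c1ccoc2c(CC=C(C)C)c(OCOC)c(CC=C(C)C)cc12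
F9 | step 8 | (2S)-2-(3,4-dimethoxyphenyl)-7-(methoxymethoxy)-6,8-bis(3-methylbut-2-en-1-yl)-2,3-dihydro-4H-chromen-4-one | COc1ccc([C@@H]2CC(=O)c3cc(CC=C(C)C)c(OCOC)c(CC=C(C)C)c3O2)cc1OC
A1 | alternative 1 | 1-[2,4-dihydroxy-3,5-bis(3-methylbut-2-en-1-yl)phenyl]ethanone | CC(=O)c1cc(CC=C(C)C)c(O)c(CC=C(C)C)c1O
A2 | alternative 1 | (2E)-1-[2,4-dihydroxy-3,5-bis(3-methylbut-2-en-1-yl)phenyl]-3-(3,4-dimethoxyphenyl)prop-2-en-1-one | COc1ccc(/C=C/C(=O)c2cc(CC=C(C)C)c(O)c(CC=C(C)C)c2O)cc1OC
A3 | alternative 2 | (2S)-2-(3,4-dimethoxyphenyl)-7-hydroxy-2,3-dihydro-4H-chromen-4-one | COc1ccc([C@@H]2CC(=O)c3ccc(O)cc3O2)cc1OC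
A4 | alternative 2 | (2S)-2-(3,4-dimethoxyphenyl)-7-hydroxy-6,8-diiodo-2,3-dihydro-4H-chromen-4-one | COc1ccc([C@@H]2CC(=O)c3cc(I)c(O)c(I)c3O2)cc1OC
A5 | alternative 3 | (2S)-2-(3,4-dimethoxyphenyl)-2,3-dihydro-4H-pyran-4-one | COc1ccc([C@@H]2CC(=O)C=CO2)cc1OC
A6 | alternative 3 | 1-methoxy-7-methyl-2-(3-methylbut-2-en-1-yl)-3-[(trimethylsilyl)oxy]octa-1,3,6-triene | COC=C(CC=C(C)C)C(O[Si](C)(C)C)=CCC=C(C)C
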